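Reckon on the L charge: the flasks share the held X and the E loading, and L is what moves.

in all of them: X 8.5 mM (held); E 0.5 mol%

| charge | L | remark | time |
|---|---|---|---|
| zeta | 45 mM | run made earlier |  |
| beta | 70 mM | run made earlier |  |
| flask | 32 mM |  | 15 min |

| run | time / min | D / % | L / % |
|---|---|---|---|
| zeta | 4.00 | 74.1 | 0.2 |
| zeta | 8.00 | 74.2 | 0 |
| zeta | 10.0 | 73.6 | 0.3 |
| zeta | 15.0 | 74.0 | 0.1 |
| zeta | 20.0 | 74.3 | 0.6 |
| beta | 4.00 | 58.2 | 0 |
| beta | 8.00 | 58.2 | 0.1 |
| beta | 10.0 | 58.4 | 0.4 |
| beta | 15.0 | 58.0 | 0 |
| beta | 20.0 | 57.6 | 0.4 |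

(scatter of a reading: 0.3 percentage points)

* D at 15 min, in percent of the L charged
* concentration of G in solution at 15 min, in percent of saturation

In both runs L lies within scatter of zero at 4.00 min, and D stays flat afterwards. My reckoning takes G as held low while L lasts, so that D is made at the pace of the gas supply, zero order in L, while a loss among species that scale with the charge grows with its square. Their ratio is one dimensionless number, the loss number N, and I try the simplest form that carries it:

yield = 1 / √(1 + N), N = (L charge / reference charge)^2

The zeta reading of 74.0% gives the reference charge, the L charge at which N is one: 49.5 mM. The beta run played no part in this, so it is the test of whether one number is enough: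

N = 2.00, yield 57.7%, read 58.0%, scatter 0.3 percentage points

For the flask, N = 0.418, so my yield is 84.0%. The forecast, on another curve through the same runs, gives a lower 83%, and 100% for G, since “G refills over more than 10 min”.

The flask gives 83.3% and 100%.

    X ⇌ G, rate k1*(csat - [G]) (kL = 0.0510 s⁻¹)
    L + G + E → E + D (k = 5.50 × 10⁵ L² mol⁻² s⁻¹)
    L + G → Q (k = 0.130 L mol⁻¹ s⁻¹)
    L + D → Z (k = 0.230 L mol⁻¹ s⁻¹)
    2 E ⇌ J (K = 5600 L mol⁻¹, k = 310 L mol⁻¹ s⁻¹)

My yield for the flask stands 0.7 points above what the flask gives. Without the step from L + D to Z, D in this flask reaches 99.7%, and without the resistance to the transfer of X to G it reaches 98.6%, so the loss of D comes from the two together. At 130 mM of L, with the loading and time held, N = 6.89 gives 35.6%, and that neighbour flask holds 35.2%.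

The numbers in the tables were generated by integration for substances that don't exist; the scatter is artificial.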